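Of the E charged to Saturday's flask, 67.0 % was not X at the last reading, after 80.0 min. That leftover is the large thing. I reckon only the small one, X.

in all of them: E 0.20 M
- Tuesday's: L 0.47 equiv; temperature 8 °C; run made earlier
- Saturday's: L 1 equiv; temperature 24 °C; run made earlier
- midnight: L 0.700 equiv; temperature 0 °C; time 4.0 h
- noon: L 0.700 equiv; temperature 30 °C; time 4.0 h

- Tuesday's (time / h: X / %): 0.200: 3; 0.667: 0; 1.00: 0; 1.50: 2; 2.50: 6; 3.00: 10; 4.00: 15
- Saturday's (time / min: X / %): 6.00: 1; 10.0: 3; 12.0: 7; 20.0: 10; 30.0: 17; 50.0: 27; 80.0: 33

(standard deviation of a reading: 1.5 percentage points)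

1. the flask that comes out highest in amount of X, in percent of the E charged, or "all alike" when all lie within 1.5 percentage points (midnight / noon / all alike)
2. X at the end, in percent of the E charged, midnight
3. X at the end, in percent of the E charged, noon

**What do you carry from Saturday's flask?** Its last reading over its L gives 0.330. I call this the catch: X at the end per L charged, both as fractions of the E charged.

**Was that the end?** Nearly, I think. In Saturday's flask, X rose more slowly over the last stretch than over the one before. The reading carries its scatter of 1.5 percentage points.

**Why divide by L?** E is charged alike in these flasks, while L differs. Taking X in proportion to L is my assumption, not a reading.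

**And noon?** It is hotter than Saturday's flask and runs longer. So I take it to its end, and my reckoning gives 23.1 %.

**Does the catch hold when cold?** I doubt it. Tuesday's flask reached 0.319 per L and was still rising. I keep the catch for hot flasks.

**Midnight, then?** It is colder than Tuesday's flask, and it gets the same time. I put it below Tuesday's 15 %, with noon highest.

The forecast says noon, with 4 % for midnight and 40 % for noon. It reads Saturday's bend as “suggesting an equilibrium or catalyst decay”, and its noon figure is higher than mine.

    L → G (k = 0.00685 min⁻¹, Ea = 94.0 kJ mol⁻¹)
    E → Z (k = 0.00279 min⁻¹, Ea = 90.0 kJ mol⁻¹)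
    Z + G → X (k = 0.0119 M⁻¹ min⁻¹, Ea = 60.0 kJ mol⁻¹)
    Z → J (k = 0.00104 min⁻¹, Ea = 94.0 kJ mol⁻¹)
    (constants at 0 °C)

The highest flask is noon, with 22.4 % against 5.42 % for midnight. The forecast for noon stands 18 points above the result, and the catch gave 23.1 %. At 0.0821 h in noon, Z goes to J at 3.3 times the rate of Z + G to X, a selectivity factor. At the end, noon holds J 77.6 % and X 22.4 %, with E at 0 % and L at 0 %. The same flask as noon with 0.170 equiv of L gives 6.37 %, where the catch says 5.61 %.

The readings come from a simulation from invented constants; the scatter is artificial.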